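All runs were generated by integration for substances that don't exist, noise included.

Late in the larch run the target has reached 35.9% of the substrate charged and gains just 3.60% over the last 0.900 h, still far short of the whole charge of substrate, the limiting reagent there.

| setting | larch | ash | alder |
|---|---|---|---|
| substrate | 0.100 M | 0.100 M | 0.0330 M |
| partner | 0.150 M | 0.220 M | 0.0500 M |
| free catalyst | 0.0100 M | 0.0100 M | 0.0100 M |
| time |  |  | 3.9 h |

| larch run: time / h | larch run: [target] / M | ash run: time / h | ash run: [target] / M |
|---|---|---|---|
| 0.17 | 0.0047 | 0.17 | 0.0062 |
| 0.53 | 0.0109 | 0.53 | 0.0162 |
| 1.0 | 0.0206 | 1.0 | 0.0281 |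
| 1.6 | 0.0252 | 1.6 | 0.0360 |
| 2.3 | 0.0302 | 2.3 | 0.0399 |
| 3.0 | 0.0323 | 3.0 | 0.0435 |
| 3.9 | 0.0359 | 3.9 | 0.0454 |

(each reading ± 8 × 10⁻⁴ M)

* apparent order in [partner] of the starting rate, round the charge of the larch run (the rate where two percent of its substrate have turned into target)
* target in the alder run at 3.9 h, as a share of the substrate charged

- Overall: substrate + partner -> target, with free catalyst as catalyst.
- Constant volume, constant temperature.
- "The second partner" is partner.
- An order is taken over about fifteen percent of the charge, up and down.

Two chemists read this stall differently. The first says the reaction also runs back and the stall is a balance. Target over the product of substrate left and partner left, each reckoned as its charge minus the target, reads 4.91 L mol⁻¹ at the last larch reading and 4.76 L mol⁻¹ at the last ash reading, and to him that looks like a constant.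

The second says the reaction runs forward and the catalyst is dying. She divides the rate by substrate left times partner left, so that time drops out and a count of catalyst working remains. Its reading, with what is left again reckoned as charge minus target, is the logarithm of the share of partner left over the share of substrate left, divided by the excess of partner charged over substrate charged. At the last larch reading this gives 3.42 L mol⁻¹. That number is the clock.

At 1.0 h the clock reads 1.66 L mol⁻¹ in larch and 1.61 L mol⁻¹ in ash, so she takes the rate as first order in partner. At the last ash reading it stands lower than in larch, at 3.12 L mol⁻¹.

I side with her. Alder has the catalyst charge of larch and nearly its ratio of partner to substrate, so I give alder the larch clock at 3.9 h. That yields 15.0% of its substrate as target.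

The forecast, “Treating this as equilibrium” and then shading down, says 15.5%, higher than mine, with an order of 0.9 against my first order.

The alder flask gives 15.6%, and the order comes out at 1.0.

    2 free catalyst ⇌ catalyst dimer, settled at all times (92.70 L mol⁻¹)
    free catalyst + substrate + partner → target + free catalyst (363.6 L² mol⁻² h⁻¹)
    2 free catalyst → 2 spent catalyst (78.12 L mol⁻¹ h⁻¹)
    target → decomposed product (0.1004 h⁻¹)

These equations hold no back step, and free catalyst goes over to spent catalyst. Loss of target to decomposed product moves the readings by 7.2 times the scatter, as a root mean square. Put on the alder result, the clock reads 3.57 L mol⁻¹, against 3.42 L mol⁻¹ for larch at the same hour.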